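**Retrosynthetic overview**
- The target acid comes from one saponification that cleaves both a methyl benzoate and a primary allylic acetate.
- The C4–C5 bond and the 4R carbinol come from a linear prenylboration of an (E)-α-methyl enal with a tertiary α,α-dimethylallyl boronate under chiral phosphoric acid catalysis (the proposed new step).
- Both (E)-trisubstituted alkenes come from cross-metathesis of aryl-allyl groups with methacrolein; the first enal is reduced to the allylic alcohol arm, the second is kept for the prenylboration.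
- The two aryl–allyl bonds are made at different times: an aromatic Claisen rearrangement first, then a Stille allylation of the ortho bromide.
- No ring is formed; the benzene ring is bought as methyl 3-bromo-4-hydroxybenzoate.

Assumption: 4,4,5,5-tetramethyl-2-(2-methylbut-3-en-2-yl)-1,3,2-dioxaborolane and the acid (R)-TRIP are taken as catalogue reagents.

**Route**

Step 1
Reactants: 1 methyl 3-bromo-4-hydroxybenzoate; 2 allyl bromide
Product: 3 methyl 3-bromo-4-(prop-2-en-1-yloxy)benzoate
Conditions: 2 (1.2 equiv), K2CO3 (1.5 equiv), acetone, reflux, 6 h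
Reagents that add atoms: none
Why: Williamson ether synthesis, SN2 O-allylation of the acidic phenoxide; no stereocentre is involved.

Step 2
Reactants: 3 methyl 3-bromo-4-(prop-2-en-1-yloxy)benzoate
Product: 5 methyl 3-bromo-4-hydroxy-5-(prop-2-en-1-yl)benzoate, via ortho-dienone 4 (not isolated)
Conditions: N,N-diethylaniline, 200 °C, argon, 8 h
Reagents that add atoms: none
Why: aromatic Claisen rearrangement ([3,3]-sigmatropic shift) to the only ortho position that carries hydrogen, followed by enolisation of the dienone to the phenol; the amine solvent suppresses acid-promoted cyclisation to a dihydrobenzofuran.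

Step 3
Reactants: 5 methyl 3-bromo-4-hydroxy-5-(prop-2-en-1-yl)benzoate
Product: 6 methyl 3-bromo-4-methoxy-5-(prop-2-en-1-yl)benzoate
Conditions: MeI (1.5 equiv), K2CO3 (2 equiv), DMF, rt, 12 h
Reagents that add atoms: iodomethane CI
Why: Williamson O-methylation (SN2) of a phenoxide made acidic by the para ester; the 2,6-substituents do not block the small electrophile.

Step 4
Reactants: 6 methyl 3-bromo-4-methoxy-5-(prop-2-en-1-yl)benzoate; 7 methacrolein
Product: 8 methyl 3-bromo-4-methoxy-5-[(2E)-3-methyl-4-oxobut-2-en-1-yl]benzoate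
Conditions: 7 (8 equiv), second-generation Hoveyda–Grubbs catalyst RuCl2(H2IMes)(=CH-C6H4-2-OiPr) (3 mol%), 1,4-benzoquinone (10 mol%), CH2Cl2, 40 °C, 16 h
Reagents that add atoms: none
Why: olefin cross-metathesis of a terminal allyl arene with an electron-poor 1,1-disubstituted partner gives the conjugated enal with thermodynamic E selectivity, and benzoquinone suppresses allyl-to-propenyl isomerisation.

Step 5
Reactants: 8 methyl 3-bromo-4-methoxy-5-[(2E)-3-methyl-4-oxobut-2-en-1-yl]benzoate
Product: 9 methyl 3-bromo-5-[(2E)-4-hydroxy-3-methylbut-2-en-1-yl]-4-methoxybenzoate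
Conditions: NaBH4 (1.0 equiv), CeCl3·7H2O (1.1 equiv), MeOH, −10 °C, 20 min
Reagents that add atoms: none
Why: Luche reduction gives clean 1,2-reduction of the enal and leaves the methyl benzoate, the aryl bromide and the alkene geometry untouched.

Step 6
Reactants: 9 methyl 3-bromo-5-[(2E)-4-hydroxy-3-methylbut-2-en-1-yl]-4-methoxybenzoate; 10 allyltributylstannane
Product: 11 methyl 3-[(2E)-4-hydroxy-3-methylbut-2-en-1-yl]-4-methoxy-5-(prop-2-en-1-yl)benzoate
Conditions: 10 (1.3 equiv), Pd(PPh3)4 (5 mol%), toluene, 100 °C, 12 h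
Reagents that add atoms: none
Why: Stille cross-coupling of the aryl bromide (activated by the meta ester) with an unsubstituted allyl stannane, so there is no regiochemical issue; the free allylic alcohol and the ester are tolerated.

Step 7
Reactants: 11 methyl 3-[(2E)-4-hydroxy-3-methylbut-2-en-1-yl]-4-methoxy-5-(prop-2-en-1-yl)benzoate
Product: 12 methyl 3-[(2E)-4-(acetyloxy)-3-methylbut-2-en-1-yl]-4-methoxy-5-(prop-2-en-1-yl)benzoate
Conditions: Ac2O (1.5 equiv), pyridine (3 equiv), DMAP (5 mol%), CH2Cl2, 0 °C to rt, 2 h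
Reagents that add atoms: acetic anhydride CC(=O)OC(C)=O
Why: DMAP-catalysed acylation of the primary alcohol; it is placed after the last zerovalent palladium step so the allylic acetate is never ionised, and the acetate later leaves in the final saponification.

Step 8
Reactants: 12 methyl 3-[(2E)-4-(acetyloxy)-3-methylbut-2-en-1-yl]-4-methoxy-5-(prop-2-en-1-yl)benzoate; 7 methacrolein
Product: 13 methyl 3-[(2E)-4-(acetyloxy)-3-methylbut-2-en-1-yl]-4-methoxy-5-[(2E)-3-methyl-4-oxobut-2-en-1-yl]benzoate
Conditions: 7 (8 equiv), second-generation Hoveyda–Grubbs catalyst RuCl2(H2IMes)(=CH-C6H4-2-OiPr) (5 mol%), 1,4-benzoquinone (10 mol%), CH2Cl2, 40 °C, 16 h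
Reagents that add atoms: none
Why: olefin cross-metathesis takes place only at the terminal allyl group, because the trisubstituted, acetoxy-deactivated alkene of the other arm is too hindered and electron-poor to enter the cycle; the enal forms E-selectively as in step 4.

Step 9
Reactants: 13 methyl 3-[(2E)-4-(acetyloxy)-3-methylbut-2-en-1-yl]-4-methoxy-5-[(2E)-3-methyl-4-oxobut-2-en-1-yl]benzoate; 14 4,4,5,5-tetramethyl-2-(2-methylbut-3-en-2-yl)-1,3,2-dioxaborolane
Product: 16 methyl 3-[(2E)-4-(acetyloxy)-3-methylbut-2-en-1-yl]-5-[(2E,4R)-4-hydroxy-3,7-dimethylocta-2,6-dien-1-yl]-4-methoxybenzoate, via pinacol borate ester 15 (not isolated)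
Conditions: 14 (1.5 equiv), (R)-TRIP [(R)-3,3'-bis(2,4,6-triisopropylphenyl)-1,1'-binaphthyl-2,2'-diyl hydrogen phosphate] (10 mol%), 4 Å molecular sieves, toluene, −20 °C to 0 °C, 48 h; then sat. aq. NaHCO3
Reagents that add atoms: none
Why: Proposed new method: a chiral-phosphoric-acid-catalysed linear prenylboration in which the tertiary allylboronate 14 reacts through a closed six-membered chair (Zimmerman–Traxler, SE2') transition state, so its unsubstituted CH2 terminus bonds to the formyl carbon and the boron-bearing CMe2 carbon becomes the alkene terminus (linear prenyl, no E/Z question because both α-substituents are methyl), while (R)-TRIP binds the pseudo-axial boronate oxygen through P–OH and the formyl C–H through P=O and, with the alkenyl group equatorial, exposes the Re face of the enal to set C4 as R, the uncatalysed background of the hindered boronate being slow enough to protect the ee; the closest known reaction type is the chiral-phosphoric-acid-catalysed allylboration of aryl and alkenyl aldehydes with unsubstituted allyl-Bpin, together with the thermal γ-selective addition of α-substituted allylboronates.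

Step 10
Reactants: 16 methyl 3-[(2E)-4-(acetyloxy)-3-methylbut-2-en-1-yl]-5-[(2E,4R)-4-hydroxy-3,7-dimethylocta-2,6-dien-1-yl]-4-methoxybenzoate
Product: 18 3-[(2E,4R)-4-hydroxy-3,7-dimethylocta-2,6-dien-1-yl]-5-[(2E)-4-hydroxy-3-methylbut-2-en-1-yl]-4-methoxybenzoic acid (CNP0122795.1), via lithium carboxylate 17 (not isolated)
Conditions: LiOH·H2O (6 equiv), THF/MeOH/H2O (3:1:1), rt, 12 h; then 1 M HCl to pH 4, 0 °C
Reagents that add atoms: lithium hydroxide [Li+].[OH-]
Why: saponification (acyl–oxygen cleavage) removes the unhindered methyl benzoate and the allylic acetate in one operation, and the cold, mildly acidic work-up protonates the carboxylate without ionising the allylic carbinol, so the 4R centre and both E alkenes are untouched.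

**Compound list**
1 | methyl 3-bromo-4-hydroxybenzoate | COC(=O)c1ccc(O)c(Br)c1 | starting material
2 | allyl bromide (3-bromoprop-1-ene) | C=CCBr | starting material
3 | methyl 3-bromo-4-(prop-2-en-1-yloxy)benzoate | COC(=O)c1ccc(OCC=C)c(Br)c1 | intermediate
4 | methyl 5-bromo-4-oxo-3-(prop-2-en-1-yl)cyclohexa-1,5-diene-1-carboxylate (transient ortho-dienone, racemic) | COC(=O)C1=CC(CC=C)C(=O)C(Br)=C1 | intermediate
5 | methyl 3-bromo-4-hydroxy-5-(prop-2-en-1-yl)benzoate | COC(=O)c1cc(Br)c(O)c(CC=C)c1 | intermediate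
6 | methyl 3-bromo-4-methoxy-5-(prop-2-en-1-yl)benzoate | COC(=O)c1cc(Br)c(OC)c(CC=C)c1 | intermediate
7 | methacrolein (2-methylprop-2-enal) | CC(=C)C=O | starting material
8 | methyl 3-bromo-4-methoxy-5-[(2E)-3-methyl-4-oxobut-2-en-1-yl]benzoate | COC(=O)c1cc(Br)c(OC)c(C/C=C(\C)C=O)c1 | intermediate
9 | methyl 3-bromo-5-[(2E)-4-hydroxy-3-methylbut-2-en-1-yl]-4-methoxybenzoate | COC(=O)c1cc(Br)c(OC)c(C/C=C(\C)CO)c1 | intermediate
10 | allyltributylstannane | C=CC[Sn](CCCC)(CCCC)CCCC | starting material
11 | methyl 3-[(2E)-4-hydroxy-3-methylbut-2-en-1-yl]-4-methoxy-5-(prop-2-en-1-yl)benzoate | COC(=O)c1cc(CC=C)c(OC)c(C/C=C(\C)CO)c1 | intermediate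
12 | methyl 3-[(2E)-4-(acetyloxy)-3-methylbut-2-en-1-yl]-4-methoxy-5-(prop-2-en-1-yl)benzoate | COC(=O)c1cc(CC=C)c(OC)c(C/C=C(\C)COC(C)=O)c1 | intermediate
13 | methyl 3-[(2E)-4-(acetyloxy)-3-methylbut-2-en-1-yl]-4-methoxy-5-[(2E)-3-methyl-4-oxobut-2-en-1-yl]benzoate | COC(=O)c1cc(C/C=C(\C)C=O)c(OC)c(C/C=C(\C)COC(C)=O)c1 | intermediate
14 | 4,4,5,5-tetramethyl-2-(2-methylbut-3-en-2-yl)-1,3,2-dioxaborolane (α,α-dimethylallyl-Bpin) | C=CC(C)(C)B1OC(C)(C)C(C)(C)O1 | starting material
15 | methyl 3-[(2E)-4-(acetyloxy)-3-methylbut-2-en-1-yl]-5-[(2E,4R)-3,7-dimethyl-4-[(4,4,5,5-tetramethyl-1,3,2-dioxaborolan-2-yl)oxy]octa-2,6-dien-1-yl]-4-methoxybenzoate | COC(=O)c1cc(C/C=C(\C)[C@H](OB2OC(C)(C)C(C)(C)O2)CC=C(C)C)c(OC)c(C/C=C(\C)COC(C)=O)c1 | intermediate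
16 | methyl 3-[(2E)-4-(acetyloxy)-3-methylbut-2-en-1-yl]-5-[(2E,4R)-4-hydroxy-3,7-dimethylocta-2,6-dien-1-yl]-4-methoxybenzoate | COC(=O)c1cc(C/C=C(\C)[C@H](O)CC=C(C)C)c(OC)c(C/C=C(\C)COC(C)=O)c1 | intermediate
17 | lithium 3-[(2E,4R)-4-hydroxy-3,7-dimethylocta-2,6-dien-1-yl]-5-[(2E)-4-hydroxy-3-methylbut-2-en-1-yl]-4-methoxybenzoate | [Li+].[O-]C(=O)c1cc(C/C=C(\C)[C@H](O)CC=C(C)C)c(OC)c(C/C=C(\C)CO)c1 | intermediate
18 | 3-[(2E,4R)-4-hydroxy-3,7-dimethylocta-2,6-dien-1-yl]-5-[(2E)-4-hydroxy-3-methylbut-2-en-1-yl]-4-methoxybenzoic acid | COc1c(C/C=C(\C)CO)cc(C(=O)O)cc1C/C=C(\C)[C@H](O)CC=C(C)C | target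

**Totals**
Total step count: 10. Longest linear sequence: 10 steps (fully linear from 1).

**Three steps most likely to fail**

Step 9 (proposed new prenylboration). The tertiary boronate is hindered and may react slowly. The acid may also promote a 1,3-boron shift to prenyl-Bpin, which would give the branched reverse-prenyl carbinol. Neither the level nor the sense of induction with this reagent has been demonstrated; if the sense proved opposite, the (S)-acid would be used. The fallback uses known chemistry, sets out from 13 and comes back at 16. Brown allylboration of 13 with (+)-B-allyldiisopinocampheylborane (from (+)-Ipc2BOMe; Et2O, −78 °C; NaBO3·4H2O work-up) delivers the unsubstituted allyl group to the Re face and gives methyl 3-[(2E)-4-(acetyloxy)-3-methylbut-2-en-1-yl]-5-[(2E,4R)-4-hydroxy-3-methylhepta-2,6-dien-1-yl]-4-methoxybenzoate F1. Cross-metathesis of the terminal vinyl group of F1 with 2-methyl-2-butene (second-generation Grubbs catalyst RuCl2(PCy3)(H2IMes)(=CHPh), neat alkene with CH2Cl2, rt) converts allyl into prenyl and gives 16.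

Step 8 (second cross-metathesis on the functionalised arene). Ruthenium hydride species may isomerise the allyl group to a propenyl arene, homodimer may persist, and the acetoxy-bearing alkene may interfere. The fallback sets out from 12 and comes back at 13. Cross-metathesis of 12 with 2-methyl-2-butene (second-generation Grubbs catalyst, rt), a much easier partner, gives methyl 3-[(2E)-4-(acetyloxy)-3-methylbut-2-en-1-yl]-4-methoxy-5-(3-methylbut-2-en-1-yl)benzoate F2. E-selective allylic oxidation of the trans methyl group of the prenyl unit (SeO2 catalytic, t-BuOOH, CH2Cl2, rt) gives methyl 3-[(2E)-4-(acetyloxy)-3-methylbut-2-en-1-yl]-5-[(2E)-4-hydroxy-3-methylbut-2-en-1-yl]-4-methoxybenzoate F3 together with some 13. MnO2 in CH2Cl2 then oxidises F3 to 13.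

Step 6 (Stille allylation). Oxidative addition at the ortho-alkoxy bromide may be slow, and palladium hydride may isomerise the product to the propenyl arene at 100 °C. The fallback reverses the polarity of the coupling, sets out from 9 and comes back at 11. Miyaura borylation of 9 (B2pin2, Pd(dppf)Cl2, KOAc, dioxane, 80 °C) gives methyl 3-[(2E)-4-hydroxy-3-methylbut-2-en-1-yl]-4-methoxy-5-(4,4,5,5-tetramethyl-1,3,2-dioxaborolan-2-yl)benzoate F4. F4 is then coupled as the aryl nucleophile with allyl bromide 2 through a π-allyl palladium intermediate (Pd(PPh3)4, K2CO3, THF/H2O, rt to 50 °C), giving 11 under conditions too mild for alkene migration.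

**Further compounds**
F1 | step 9 | methyl 3-[(2E)-4-(acetyloxy)-3-methylbut-2-en-1-yl]-5-[(2E,4R)-4-hydroxy-3-methylhepta-2,6-dien-1-yl]-4-methoxybenzoate | COC(=O)c1cc(C/C=C(\C)[C@H](O)CC=C)c(OC)c(C/C=C(\C)COC(C)=O)c1
F2 | step 8 | methyl 3-[(2E)-4-(acetyloxy)-3-methylbut-2-en-1-yl]-4-methoxy-5-(3-methylbut-2-en-1-yl)benzoate | COC(=O)c1cc(CC=C(C)C)c(OC)c(C/C=C(\C)COC(C)=O)c1
F3 | step 8 | methyl 3-[(2E)-4-(acetyloxy)-3-methylbut-2-en-1-yl]-5-[(2E)-4-hydroxy-3-methylbut-2-en-1-yl]-4-methoxybenzoate | COC(=O)c1cc(C/C=C(\C)CO)c(OC)c(C/C=C(\C)COC(C)=O)c1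
F4 | step 6 | methyl 3-[(2E)-4-hydroxy-3-methylbut-2-en-1-yl]-4-methoxy-5-(4,4,5,5-tetramethyl-1,3,2-dioxaborolan-2-yl)benzoate | COC(=O)c1cc(B2OC(C)(C)C(C)(C)O2)c(OC)c(C/C=C(\C)CO)c1
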